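## Structural features

Broussonol D is a flavonol with three rings: ring A (C4a–C8a, phloroglucinol type, 5-OH, 7-OH, prenyl at C8), ring C (a 3-hydroxy-γ-pyranone: O1, C2, C3–OH, C4=O) and ring B (a catechol on C2, 3′,4′-OH, prenyl at C5′). Ring A is fused to ring C through C4a–C8a, and ring B is joined by the C2–C1′ bond. There is no stereocentre, so no stereocentres stand next to each other. The fragile groups are the two trisubstituted alkenes, each ortho to a phenol (acid closes them to 2,2-dimethylchromans; halogens, peracids and hydrogenation attack them), the air-sensitive catechol, and the 3-hydroxypyranone, which is degraded by prolonged alkaline peroxide. The real difficulty is threefold: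
- the fully substituted pyranone carrying oxygen at C3 in a 5-oxygenated series;
- the prenyl at C8, which must sit between O1 and O7 and not at C6;
- protecting groups that can be removed without hydrogen or strong acid.

The key step exploits C3 of ring C. It is a single carbon bearing a heteroatom, flanked by C2 (bonded to O1 and ring B) and C4 (bonded to C4a of ring A). C3 can therefore be the carbon of a nitroalkane that condenses with an aldehyde on each side, so ring C closes at the C3–C4 carbon–carbon bond. The step also uses the fact that the only free hydroxyl of the ring A partner lies between the formyl carbon and the prenyl-bearing carbon, so it must become O1 next to C8.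

## Logic of the disconnections

15 ⇒ 14. The four aryl O–CH2 bonds of acetals at O5, O7, O3′ and O4′ are added in the retrosynthetic sense. The free phenols would not survive alkaline peroxide and would compete as nucleophiles. Methoxymethyl acetals are chosen because they come off without hydrogen and without strong Lewis acid. There is no skeletal gain. The demand on the forward step is a solvolysis mild enough for a prenyl group ortho to each liberated hydroxyl.

14 ⇒ 11. The C3–OH and C4=O bonds are cut and replaced by C3–NO2 and C4–H, with C2 returned to sp3. A nitro group at C3 is the one substituent that makes C3 a carbon nucleophile for ring closure and can afterwards be exchanged for oxygen. The pyranone oxidation pattern is reduced to a conjugated nitroalkene. The forward step needs a nucleophilic oxidant that attacks only the electron-poor C3=C4 bond and spares both prenyl alkenes.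

11 ⇒ 3 + 8 (key disconnection). The O1–C2 bond and the C3=C4 bond are cut. In one sentence: ring C is closed at C3–C4 by a tandem oxa-Michael/nitro-aldol condensation of 3 with 8. The cut splits a C33 intermediate into two benzaldehyde-derived halves of similar size, each carrying one prenyl group. The question of C8 versus C6 is reduced to which hydroxyl of 3 is free. The forward step requires a hindered, hydrogen-bonded phenol to add reversibly and the sequence to be driven by an irreversible dehydration.

8 ⇒ 6. The C=C bond of the nitroalkene (C2=C3 of the target) is cut, giving an aldehyde and a one-carbon nitroalkane. The gain is a commercial C1 reagent as the source of C3. The condensation must leave acetals and the prenyl group intact.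

6 ⇒ 5 ⇒ 4. The aryl–CH2 bond of the ring B prenyl (C5′–C1‴) is cut, then the two O–CH2 acetal bonds. The bromine of commercial 4 already sits at C5′, so the prenyl position needs no regiochemical decision. The coupling must deliver the linear and not the branched allyl isomer.

3 ⇒ 2 ⇒ 1. The two O–CH2 acetal bonds are cut, then the aryl–CH2 bond of the ring A prenyl (C8–C1″). In 1 the two ring CH carbons are equivalent, so C-prenylation cannot give a regioisomer. The sorting of the three hydroxyls is left to acetal formation, where the hydroxyl wedged between formyl and prenyl is the least reactive. The demand is that selectivity in the bis-acetalisation.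

## Other disconnections considered

Alternative 1: the first that comes to mind. Cut O1–C2 and C2–C3 (chalcone route). Forward: Claisen–Schmidt condensation of methyl ketone A1 with 6 to the 2′-hydroxychalcone A2, then Algar–Flynn–Oyamada oxidation, in which the phenoxide closes ring C at O1 onto the epoxidised enone to give 14. Ground for preferring the chosen plan: A2 carries a 6′-alkoxy group (required for the 5-OH). Such a group twists the aryl ketone and favours opening of the epoxide at Cα, a five-membered closure that leads to aurones. The ring size of the key step is therefore not secured by the substrate. A1 needs the same regiochemical solution as 3, so nothing is saved there. The chosen route is one step longer, but its ring closure can only give the six-membered ring.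

Alternative 2: cut both aryl–prenyl bonds (C8–C1″ and C5′–C1‴) on an intact flavonol core. Forward: the parent pentahydroxyflavone A3 is converted to bis-ether A4 (5-O-prenyl, 4′-O-(1,1-dimethylallyl), 3,7,3′-tris-methoxymethyl). One thermal or Eu(fod)3-assisted operation then moves the O5 prenyl to C6 and on to C8 (Claisen–Cope) and the O4′ group to C5′ (Claisen). Ground: the regiochemistry of both shifts is secured, but A4 requires the five hydroxyls of A3 to be sorted into three classes. Two different allylic ethers must be placed on the least reactive (5-OH) and on one of two similar catechol hydroxyls. This protecting-group sequence is longer than the whole chosen route, and the two rearrangements have different thermal demands.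

Alternative 3: cut C4–C4a, C3–C4 and O1–C2 (three components). Forward: palladium-catalysed carbonylative Sonogashira coupling/6-endo cyclisation (PdCl2(PPh3)2, CO, amine) of iodophenol A5 with alkyne A6 to flavone A7, then C3 metalation, borylation and oxidation. Ground: A5 needs either iodination of a prenylated, electron-rich phenol (iodonium attacks the alkene and closes it onto the phenol) or prenylation of a polyoxygenated iodophenol. The annulation gives a flavone, so the C3 oxygen costs extra steps in the presence of acetal-directed lithiation sites. The 6-endo/5-exo choice of the ynone is again not secured by the substrate.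

Key step: step 6

Assumption: 1, 4 and the reagents chloromethyl methyl ether, 1-bromo-3-methylbut-2-ene, tributyl(3-methylbut-2-en-1-yl)stannane and nitromethane are taken as commercial. The target has no stereocentre, so racemic intermediates suffice.

## Steps

Step 1
Reactants: 1 2,4,6-trihydroxybenzaldehyde
Product: 2 2,4,6-trihydroxy-3-(3-methylbut-2-en-1-yl)benzaldehyde
Conditions: 1-bromo-3-methylbut-2-ene (1 equiv), 10% aq KOH, 0 °C to rt
Reagents that add atoms: 1-bromo-3-methylbut-2-ene, CC(C)=CCBr
Why: C-alkylation of a phloroglucinol-type phenoxide (a vinylogous enolate) by a soft allylic bromide in water, where solvation of oxygen favours attack through carbon. C3 and C5 of 1 are equivalent, so only one mono-C-prenyl product is possible, and one equivalent of bromide limits dialkylation.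

Step 2
Reactants: 2 2,4,6-trihydroxy-3-(3-methylbut-2-en-1-yl)benzaldehyde
Product: 3 2-hydroxy-4,6-bis(methoxymethoxy)-3-(3-methylbut-2-en-1-yl)benzaldehyde
Conditions: MOMCl (2.2 equiv), i-Pr2NEt, CH2Cl2, 0 °C
Reagents that add atoms: chloromethyl methyl ether, COCCl
Why: O-alkylation of phenols to methoxymethyl acetals. The 4-OH (para to CHO, not hydrogen-bonded) should react first. Of the two chelating ortho hydroxyls, the one flanked only by H (6-OH) should be alkylated, while the 2-OH between CHO and prenyl stays in the hydrogen bond; this places the later O1 next to the prenyl group.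

Step 3
Reactants: 4 3-bromo-4,5-dihydroxybenzaldehyde
Product: 5 3-bromo-4,5-bis(methoxymethoxy)benzaldehyde
Conditions: MOMCl (2.5 equiv), i-Pr2NEt, CH2Cl2, 0 °C to rt
Reagents that add atoms: chloromethyl methyl ether, COCCl
Why: exhaustive acetalisation of both catechol hydroxyls; no selectivity is needed, and the acetals make the catechol stable to base and oxidant in the later steps.

Step 4
Reactants: 5 3-bromo-4,5-bis(methoxymethoxy)benzaldehyde
Product: 6 3,4-bis(methoxymethoxy)-5-(3-methylbut-2-en-1-yl)benzaldehyde
Conditions: tributyl(3-methylbut-2-en-1-yl)stannane, Pd(PPh3)4 (cat.), DMF, 95 °C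
Reagents that add atoms: tributyl(3-methylbut-2-en-1-yl)stannane, CCCC[Sn](CCCC)(CCCC)CC=C(C)C
Why: Stille coupling. Zerovalent palladium inserts into the C–Br bond, and the aryl(η3-prenyl)palladium intermediate should reductively eliminate at the unsubstituted allyl terminus to give the linear prenyl arene. The aldehyde and acetals are inert.

Step 5
Reactants: 6 3,4-bis(methoxymethoxy)-5-(3-methylbut-2-en-1-yl)benzaldehyde
Product: 8 1,2-bis(methoxymethoxy)-3-(3-methylbut-2-en-1-yl)-5-[(E)-2-nitroethenyl]benzene, via nitro alcohol 7 (not isolated)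
Conditions: MeNO2 (solvent), NH4OAc, 90 °C
Reagents that add atoms: nitromethane, C[N+](=O)[O-]
Why: Henry (nitro-aldol) condensation. Dehydration of 7 should give the conjugated E-nitroalkene as the thermodynamic isomer, and the buffered medium should leave acetals and the prenyl alkene untouched.

Step 6
Reactants: 3 2-hydroxy-4,6-bis(methoxymethoxy)-3-(3-methylbut-2-en-1-yl)benzaldehyde; 8 1,2-bis(methoxymethoxy)-3-(3-methylbut-2-en-1-yl)-5-[(E)-2-nitroethenyl]benzene
Product: 11 2-[3,4-bis(methoxymethoxy)-5-(3-methylbut-2-en-1-yl)phenyl]-5,7-bis(methoxymethoxy)-8-(3-methylbut-2-en-1-yl)-3-nitro-2H-chromene (racemic), via oxa-Michael adduct 9 (not isolated), via nitro aldol 10 (not isolated)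
Conditions: DABCO (1 equiv), MeCN, 60 °C, slow addition of 8
Reagents that add atoms: none
Why: Tandem oxa-Michael/Henry (nitro-aldol) condensation, a known route from salicylaldehydes and β-nitrostyrenes to 2-aryl-3-nitro-2H-chromenes. DABCO deprotonates the only free phenol of 3; the phenoxide adds to the β-carbon of 8 (O1–C2, reversible), and the nitronate of 9 attacks the neighbouring formyl carbon (C3–C4) in a 6-(enolexo)-exo-trig closure to give 10. E1cB loss of water from 10 is irreversible, gives the nitroalkene conjugated with ring A and pulls both reversible additions forward, which should compensate for the hindered, hydrogen-bonded phenol and the electron-rich aldehyde. Ring C is thus closed at a carbon–carbon bond, whereas the usual closures are at O1. Regiochemistry needs no control here: 3 has one free hydroxyl, between the formyl and the prenyl-bearing carbon, so O1 ends next to C8 and a 6-prenyl isomer cannot form. The one new stereocentre, C2, forms as a racemate under no control and is left so, because it becomes sp2 in step 7. The step needs O- over C-attack of the phenoxide (expected for a formyl-stabilised phenoxide whose para carbon is flanked by two acetal groups) and condensation over amine-induced oligomerisation of 8 (kept low by slow addition); acetals and both prenyl groups are inert to DABCO.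

Step 7
Reactants: 11 2-[3,4-bis(methoxymethoxy)-5-(3-methylbut-2-en-1-yl)phenyl]-5,7-bis(methoxymethoxy)-8-(3-methylbut-2-en-1-yl)-3-nitro-2H-chromene
Product: 14 3-hydroxy-2-[3,4-bis(methoxymethoxy)-5-(3-methylbut-2-en-1-yl)phenyl]-5,7-bis(methoxymethoxy)-8-(3-methylbut-2-en-1-yl)-4H-chromen-4-one, via nitro epoxide 12 (not isolated), via chromane-3,4-dione 13 (not isolated)
Conditions: 30% aq H2O2 (excess), aq NaOH, THF, 0 °C to rt; NaH2PO4 work-up
Reagents that add atoms: hydrogen peroxide, OO
Why: Nucleophilic (Weitz–Scheffer-type) epoxidation of the conjugated nitroalkene by hydroperoxide anion gives α-nitro epoxide 12. A second hydroperoxide opens it at benzylic C4, the C3 alkoxide expels nitrite, and Kornblum–DeLaMare fragmentation of the 4-hydroperoxy ketone gives dione 13, which enolises through its acidic C2–H to the aromatic 3-hydroxypyranone; this conversion of 2-aryl-3-nitro-2H-chromenes into flavonols is a known reaction. Hydroperoxide anion attacks only the electron-poor C3=C4 bond, so the two electron-rich prenyl alkenes and the acetals should survive.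

Step 8
Reactants: 14 3-hydroxy-2-[3,4-bis(methoxymethoxy)-5-(3-methylbut-2-en-1-yl)phenyl]-5,7-bis(methoxymethoxy)-8-(3-methylbut-2-en-1-yl)-4H-chromen-4-one
Product: 15 Broussonol D, 2-[3,4-dihydroxy-5-(3-methylbut-2-en-1-yl)phenyl]-3,5,7-trihydroxy-8-(3-methylbut-2-en-1-yl)-4H-chromen-4-one
Conditions: 3 M aq HCl, MeOH, 45 °C, Ar, short reaction time
Reagents that add atoms: none
Why: Acid-catalysed acetal solvolysis (transfer of the CH2 unit to methanol) should remove all four methoxymethyl groups. Dilute acid, moderate temperature and short contact are chosen because each freed phenol next to a prenyl group (7-OH/C8, 4′-OH/C5′) could add to the alkene under stronger acid.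

## Compound list

1 | 2,4,6-trihydroxybenzaldehyde | O=Cc1c(O)cc(O)cc1O | starting material
2 | 2,4,6-trihydroxy-3-(3-methylbut-2-en-1-yl)benzaldehyde | O=Cc1c(O)c(CC=C(C)C)c(O)cc1O | intermediate
3 | 2-hydroxy-4,6-bis(methoxymethoxy)-3-(3-methylbut-2-en-1-yl)benzaldehyde | O=Cc1c(O)c(CC=C(C)C)c(OCOC)cc1OCOC | intermediate
4 | 3-bromo-4,5-dihydroxybenzaldehyde | O=Cc1cc(O)c(O)c(Br)c1 | starting material
5 | 3-bromo-4,5-bis(methoxymethoxy)benzaldehyde | O=Cc1cc(OCOC)c(OCOC)c(Br)c1 | intermediate
6 | 3,4-bis(methoxymethoxy)-5-(3-methylbut-2-en-1-yl)benzaldehyde | O=Cc1cc(OCOC)c(OCOC)c(CC=C(C)C)c1 | intermediate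
7 | 1-[3,4-bis(methoxymethoxy)-5-(3-methylbut-2-en-1-yl)phenyl]-2-nitroethan-1-ol (racemic, not isolated) | OC(C[N+](=O)[O-])c1cc(OCOC)c(OCOC)c(CC=C(C)C)c1 | intermediate
8 | 1,2-bis(methoxymethoxy)-3-(3-methylbut-2-en-1-yl)-5-[(E)-2-nitroethenyl]benzene | [O-][N+](=O)/C=C/c1cc(OCOC)c(OCOC)c(CC=C(C)C)c1 | intermediate
9 | 2-{1-[3,4-bis(methoxymethoxy)-5-(3-methylbut-2-en-1-yl)phenyl]-2-nitroethoxy}-4,6-bis(methoxymethoxy)-3-(3-methylbut-2-en-1-yl)benzaldehyde (racemic, not isolated) | O=Cc1c(OC(C[N+](=O)[O-])c2cc(OCOC)c(OCOC)c(CC=C(C)C)c2)c(CC=C(C)C)c(OCOC)cc1OCOC | intermediate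
10 | 2-[3,4-bis(methoxymethoxy)-5-(3-methylbut-2-en-1-yl)phenyl]-5,7-bis(methoxymethoxy)-8-(3-methylbut-2-en-1-yl)-3-nitrochroman-4-ol (racemic diastereomer mixture, not isolated) | OC1C([N+](=O)[O-])C(c2cc(OCOC)c(OCOC)c(CC=C(C)C)c2)Oc2c(CC=C(C)C)c(OCOC)cc(OCOC)c12 | intermediate
11 | 2-[3,4-bis(methoxymethoxy)-5-(3-methylbut-2-en-1-yl)phenyl]-5,7-bis(methoxymethoxy)-8-(3-methylbut-2-en-1-yl)-3-nitro-2H-chromene (racemic at C2) | [O-][N+](=O)C1=Cc2c(OCOC)cc(OCOC)c(CC=C(C)C)c2OC1c1cc(OCOC)c(OCOC)c(CC=C(C)C)c1 | intermediate
12 | 3,4-epoxide of 11: 2-[3,4-bis(methoxymethoxy)-5-(3-methylbut-2-en-1-yl)phenyl]-5,7-bis(methoxymethoxy)-8-(3-methylbut-2-en-1-yl)-3-nitro-3,4-epoxychromane (racemic, relative configuration not fixed, not isolated) | [O-][N+](=O)C12OC1c1c(OCOC)cc(OCOC)c(CC=C(C)C)c1OC2c1cc(OCOC)c(OCOC)c(CC=C(C)C)c1 | intermediate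
13 | 2-[3,4-bis(methoxymethoxy)-5-(3-methylbut-2-en-1-yl)phenyl]-5,7-bis(methoxymethoxy)-8-(3-methylbut-2-en-1-yl)chromane-3,4-dione (racemic, not isolated) | O=C1C(=O)c2c(OCOC)cc(OCOC)c(CC=C(C)C)c2OC1c1cc(OCOC)c(OCOC)c(CC=C(C)C)c1 | intermediate
14 | 3-hydroxy-2-[3,4-bis(methoxymethoxy)-5-(3-methylbut-2-en-1-yl)phenyl]-5,7-bis(methoxymethoxy)-8-(3-methylbut-2-en-1-yl)-4H-chromen-4-one | O=c1c(O)c(-c2cc(OCOC)c(OCOC)c(CC=C(C)C)c2)oc2c(CC=C(C)C)c(OCOC)cc(OCOC)c12 | intermediate
15 | Broussonol D, 2-[3,4-dihydroxy-5-(3-methylbut-2-en-1-yl)phenyl]-3,5,7-trihydroxy-8-(3-methylbut-2-en-1-yl)-4H-chromen-4-one (no stereocentre) | CC(C)=CCc1cc(-c2oc3c(CC=C(C)C)c(O)cc(O)c3c(=O)c2O)cc(O)c1O | target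

## Step count and least certain steps

Total step count: 8. Longest linear sequence: 6 steps (steps 3, 4, 5, 6, 7, 8 from 4).

Step 6 (key step). The most likely failure is an unfavourable oxa-Michael equilibrium. The phenol of 3 is hydrogen-bonded to the formyl group and flanked by the prenyl chain, and the formyl carbon carries two ortho oxygen donors, so amine-induced oligomerisation of 8 may outrun ring closure. Fallback (known chemistry, ring C closed at O1 instead): it sets out from 3 and uses 6. Addition of MeMgBr (excess, THF, −78 to 0 °C) to 3 gives the benzylic carbinol F1. MnO2 in CH2Cl2 oxidises it to the methyl ketone F2 (the same compound as A1). Claisen–Schmidt condensation of F2 with 6 (KOH, EtOH) gives the chalcone F3 (the same compound as A2). Algar–Flynn–Oyamada oxidation (H2O2, NaOH, MeOH, 0 °C) then returns to the route at 14.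

Step 7. The risk is over-oxidation: hydroperoxide may cleave the C3–C4 bond of dione 13 or of the product. A second risk is base-induced shift of the double bond of 11 into the 2-position, giving a nitro enol ether that no longer accepts hydroperoxide. Fallback (stepwise, oxidation level reached by autoxidation instead of peroxide fragmentation): it sets out from 11. Epoxidation with tert-butyl hydroperoxide and catalytic t-BuOK in THF at −40 °C allows 12 to be isolated. Opening with water (aq NaHCO3, THF) expels nitrite and, after α-ketol shift, gives the dihydroflavonol F4. Base-mediated air dehydrogenation (K2CO3, DMSO, air) returns to the route at 14.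

Step 2. The risk is acetalisation of the wrong ortho hydroxyl, which would leave the free OH away from the prenyl group and lead to the 6-prenyl series. Fallback (regiochemistry fixed by a sigmatropic shift instead of a selective protection): it sets out from 1. Bis-acetalisation (MOMCl, i-Pr2NEt) gives the known chelated phenol F5. O-allylation (allyl bromide, K2CO3, DMF) gives the allyl ether F6. Claisen rearrangement (N,N-diethylaniline, 190 °C) can deliver the allyl group only to the free ortho carbon and gives the 3-allyl phenol F7. Cross-metathesis of F7 with 2-methylbut-2-ene (second-generation Grubbs catalyst RuCl2(=CHPh)(H2IMes)(PCy3), CH2Cl2, 40 °C) returns to the route at 3.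

Step 8. The risk is acid-catalysed addition of the freed 7-OH and 4′-OH to the neighbouring prenyl alkenes (2,2-dimethylchroman formation) and hydration of the alkenes, in competition with acetal cleavage. Fallback (silyl transfer in an aprotic medium followed by neutral hydrolysis, in place of protic acid): it sets out from 14. TMSOTf and 2,2′-bipyridyl in MeCN at 0 °C exchange the acetals for silyl ethers and give the pentakis(trimethylsilyl) ether F8, which is not isolated. Addition of water at pH 7 hydrolyses F8 and returns to the route at 15.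

## Further compounds

F1 | step 6 | 2-(1-hydroxyethyl)-3,5-bis(methoxymethoxy)-6-(3-methylbut-2-en-1-yl)phenol (racemic) | CC(O)c1c(O)c(CC=C(C)C)c(OCOC)cc1OCOC
F2 | step 6 | 1-[2-hydroxy-4,6-bis(methoxymethoxy)-3-(3-methylbut-2-en-1-yl)phenyl]ethan-1-one | CC(=O)c1c(O)c(CC=C(C)C)c(OCOC)cc1OCOC
F3 | step 6 | (E)-3-[3,4-bis(methoxymethoxy)-5-(3-methylbut-2-en-1-yl)phenyl]-1-[2-hydroxy-4,6-bis(methoxymethoxy)-3-(3-methylbut-2-en-1-yl)phenyl]prop-2-en-1-one | O=C(/C=C/c1cc(OCOC)c(OCOC)c(CC=C(C)C)c1)c1c(O)c(CC=C(C)C)c(OCOC)cc1OCOC
F4 | step 7 | 3-hydroxy-2-[3,4-bis(methoxymethoxy)-5-(3-methylbut-2-en-1-yl)phenyl]-5,7-bis(methoxymethoxy)-8-(3-methylbut-2-en-1-yl)chroman-4-one (racemic, relative configuration not fixed) | O=C1c2c(OCOC)cc(OCOC)c(CC=C(C)C)c2OC(c2cc(OCOC)c(OCOC)c(CC=C(C)C)c2)C1O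
F5 | step 2 | 2-hydroxy-4,6-bis(methoxymethoxy)benzaldehyde | O=Cc1c(O)cc(OCOC)cc1OCOC
F6 | step 2 | 2-(allyloxy)-4,6-bis(methoxymethoxy)benzaldehyde | O=Cc1c(OCC=C)cc(OCOC)cc1OCOC
F7 | step 2 | 3-allyl-2-hydroxy-4,6-bis(methoxymethoxy)benzaldehyde | O=Cc1c(O)c(CC=C)c(OCOC)cc1OCOC
F8 | step 8 | 2-[3,4-bis(trimethylsilyloxy)-5-(3-methylbut-2-en-1-yl)phenyl]-3,5,7-tris(trimethylsilyloxy)-8-(3-methylbut-2-en-1-yl)-4H-chromen-4-one | O=c1c(O[Si](C)(C)C)c(-c2cc(O[Si](C)(C)C)c(O[Si](C)(C)C)c(CC=C(C)C)c2)oc2c(CC=C(C)C)c(O[Si](C)(C)C)cc(O[Si](C)(C)C)c12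
A1 | alternative 1 | 1-[2-hydroxy-4,6-bis(methoxymethoxy)-3-(3-methylbut-2-en-1-yl)phenyl]ethan-1-one | CC(=O)c1c(O)c(CC=C(C)C)c(OCOC)cc1OCOC
A2 | alternative 1 | (E)-3-[3,4-bis(methoxymethoxy)-5-(3-methylbut-2-en-1-yl)phenyl]-1-[2-hydroxy-4,6-bis(methoxymethoxy)-3-(3-methylbut-2-en-1-yl)phenyl]prop-2-en-1-one | O=C(/C=C/c1cc(OCOC)c(OCOC)c(CC=C(C)C)c1)c1c(O)c(CC=C(C)C)c(OCOC)cc1OCOC
A3 | alternative 2 | 2-(3,4-dihydroxyphenyl)-3,5,7-trihydroxy-4H-chromen-4-one (quercetin) | O=c1c(O)c(-c2ccc(O)c(O)c2)oc2cc(O)cc(O)c12
A4 | alternative 2 | 3,7-bis(methoxymethoxy)-2-[3-(methoxymethoxy)-4-(2-methylbut-3-en-2-yloxy)phenyl]-5-(3-methylbut-2-en-1-yloxy)-4H-chromen-4-one | O=c1c(OCOC)c(-c2ccc(OC(C)(C)C=C)c(OCOC)c2)oc2cc(OCOC)cc(OCC=C(C)C)c12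
A5 | alternative 3 | 2-iodo-3,5-bis(methoxymethoxy)-6-(3-methylbut-2-en-1-yl)phenol | Oc1c(I)c(OCOC)cc(OCOC)c1CC=C(C)C
A6 | alternative 3 | 5-ethynyl-1,2-bis(methoxymethoxy)-3-(3-methylbut-2-en-1-yl)benzene | C#Cc1cc(OCOC)c(OCOC)c(CC=C(C)C)c1
A7 | alternative 3 | 2-[3,4-bis(methoxymethoxy)-5-(3-methylbut-2-en-1-yl)phenyl]-5,7-bis(methoxymethoxy)-8-(3-methylbut-2-en-1-yl)-4H-chromen-4-one | O=c1cc(-c2cc(OCOC)c(OCOC)c(CC=C(C)C)c2)oc2c(CC=C(C)C)c(OCOC)cc(OCOC)c12
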